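**Retrosynthetic overview**
- The target comes from a bicyclic 2α,3α-diol S-ethyl thioester by bis-angeloylation, followed by a neutral acyl cross-coupling that forms C12–C13 with the Z-enoate already in place.
- Rings A and B form in one radical cascade. A C4 tertiary radical closes ring A (6-endo on C5=C10), and the resulting C10 radical closes ring B (6-exo Giese addition on C9=C11). The Δ7-enal is already present in the chain.
- The cis-2,3-diol pair is bought as D-erythronolactone acetonide. It controls the configuration at C5, C10 and C9 during the cascade.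
- The acyclic precursor is built by acetylide displacement, carboalumination/allylation (giving E-C5=C10), cross metathesis, α-iodination and a Heck reaction.

Assumption: positions are given in labdane numbering (C1–C20); catalysts, ligands and the benzoxazolium salt are purchased reagents.

**Step 1**
Reactants: 1 (−)-2,3-O-isopropylidene-D-erythronolactone; 2 methylmagnesium bromide
Product: 3 2-[(4R,5R)-5-(hydroxymethyl)-2,2-dimethyl-1,3-dioxolan-4-yl]propan-2-ol
Conditions: MeMgBr (3.5 equiv), THF, 0 °C to rt; aq NH4Cl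
Reagents that add atoms: methylmagnesium bromide (2), C[Mg]Br
Why: Double Grignard addition to the lactone carbonyl builds the C4 gem-dimethyl carbinol and frees C1 as CH2OH, while the two dioxolane stereocentres (future C2 and C3) are not touched.

**Step 2**
Reactants: 3 diol
Product: 5 [(4R,5R)-2,2-dimethyl-5-{2-[(triethylsilyl)oxy]propan-2-yl}-1,3-dioxolan-4-yl]methyl 4-methylbenzenesulfonate, via hydroxy tosylate 4 (not isolated)
Conditions: TsCl, Et3N, DMAP (cat.), CH2Cl2, 0 °C; then TESOTf, 2,6-lutidine, −78 to 0 °C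
Reagents that add atoms: tosyl chloride, Cc1ccc(cc1)S(=O)(=O)Cl; triethylsilyl triflate, CC[Si](CC)(CC)OS(=O)(=O)C(F)(F)F
Why: Chemoselective sulfonylation of the primary hydroxyl, followed by silyl triflate capping of the tertiary one in the same flask, prevents internal Williamson closure to a tetrahydrofuran in step 3 and iodoetherification in step 6.

**Step 3**
Reactants: 5 tosylate; 6 lithium acetylide–ethylenediamine complex
Product: 7 {2-[(4R,5R)-2,2-dimethyl-5-(prop-2-yn-1-yl)-1,3-dioxolan-4-yl]propan-2-yl}oxy(triethyl)silane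
Conditions: LiC≡CH·H2NCH2CH2NH2 (3 equiv), DMSO, rt
Reagents that add atoms: lithium acetylide–ethylenediamine (6), [Li+].[C-]#C.NCCN
Why: SN2 alkylation of acetylide at the primary tosylate forms the C1–C10 bond without touching a stereocentre.

**Step 4**
Reactants: 7 alkyne; 8 trimethylaluminium; 9 allyl bromide
Product: 11 triethylsilyl ether of 2-{(4R,5R)-2,2-dimethyl-5-[(2E)-2-methylhexa-2,5-dien-1-yl]-1,3-dioxolan-4-yl}propan-2-ol, via alkenylalane 10 (not isolated)
Conditions: AlMe3 (3 equiv), Cp2ZrCl2 (25 mol%), CH2Cl2, 0 °C to rt; then allyl bromide, Pd(PPh3)4 (5 mol%), THF, rt; Rochelle salt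
Reagents that add atoms: trimethylaluminium (8), C[Al](C)C; allyl bromide (9), C=CCBr
Why: Negishi carboalumination adds CH3 and Al syn with Al on the terminal carbon, and the palladium-catalysed alkenyl–allyl coupling proceeds with retention, so the C5=C10 alkene is purely E and the skipped diene is set up.

**Step 5**
Reactants: 11 diene; 12 (E)-crotonaldehyde
Product: 13 (2E,5E)-7-[(4R,5R)-2,2-dimethyl-5-{2-[(triethylsilyl)oxy]propan-2-yl}-1,3-dioxolan-4-yl]-6-methylhepta-2,5-dienal
Conditions: crotonaldehyde (5 equiv), second-generation Hoveyda–Grubbs catalyst (3 mol%), 1,4-benzoquinone (10 mol%), CH2Cl2, 40 °C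
Reagents that add atoms: crotonaldehyde (12), C/C=C/C=O
Why: In this olefin cross metathesis only the monosubstituted alkene reacts, it gives the E-enal (C7=C8–C17HO), and benzoquinone suppresses hydride-induced migration of the 1,4-diene.

**Step 6**
Reactants: 13 enal
Product: 15 (2Z,5E)-7-[(4R,5R)-5-(2-hydroxypropan-2-yl)-2,2-dimethyl-1,3-dioxolan-4-yl]-2-iodo-6-methylhepta-2,5-dienal, via TES iodoenal 14 (not isolated)
Conditions: I2 (1.5 equiv), pyridine/CH2Cl2, 0 °C to rt, dark; aq Na2S2O3; crude in THF, HF·pyridine, 0 °C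
Reagents that add atoms: iodine, [I][I]
Why: Johnson α-iodination (pyridine conjugate addition, iodination, elimination) gives the thermodynamic Z-iodoenal with iodine cis to C6, which is the geometry ring B needs, and fluoride then frees the carbinol once iodine has been removed.

**Step 7**
Reactants: 16 acryloyl chloride; 17 ethanethiol
Product: 18 S-ethyl prop-2-enethioate
Conditions: pyridine (1.0 equiv), BHT (cat.), CH2Cl2, −78 to 0 °C
Reagents that add atoms: ethanethiol (17), CCS
Why: S-acylation of the thiol by the acid chloride at low temperature is faster than thia-Michael addition.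

**Step 8**
Reactants: 15 iodoenal; 18 thioacrylate
Product: 19 S-ethyl (2E,4E,7E)-4-formyl-9-[(4R,5R)-5-(2-hydroxypropan-2-yl)-2,2-dimethyl-1,3-dioxolan-4-yl]-8-methylnona-2,4,7-trienethioate
Conditions: 18 (3 equiv), Pd(OAc)2 (10 mol%), Ag2CO3 (0.6 equiv), MeCN, 45 °C, dark
Reagents that add atoms: S-ethyl prop-2-enethioate (18), C=CC(=O)SCC
Why: This amine-free, silver-mediated Heck reaction retains the alkenyl iodide geometry and forms the new C9=C11 bond E, and the thioester C–S bond is inert to zerovalent palladium when no copper or zinc cofactor is present.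

**Step 9 (key step)**
Reactants: 19 hydroxy trienal thioester
Product: 21 S-ethyl (2R,3S,5R,9R,10S)-2,3-(isopropylidenedioxy)-17-oxo-13,14,15,16-tetranorlabd-7-ene-12-thioate, via alkoxybenzoxazoline 20 (not isolated)
Conditions: 5,7-di-tert-butyl-3-phenylbenzoxazolium tetrafluoroborate (1.2 equiv), pyridine (1.2 equiv), MTBE, rt, 20 min, filter; then [Ir(ppy)2(dtbbpy)]PF6 (2 mol%), NaOAc (30 mol%), MTBE/DMA, 2 mM, 450 nm LEDs, rt
Reagents that add atoms: none
Why: Proposed new method: the carbinol condenses with the benzoxazolium salt to 20, and photocatalytic oxidation, deprotonation and β-scission of 20 release the C4 tertiary radical exactly where the C–O bond was; this β-oxygenated radical closes ring A 6-endo at the CH end of the E-C5=C10 alkene (5-exo would have to join two fully substituted carbons), the nucleophilic C10 radical closes ring B by a polarity-matched 6-exo Giese addition to C9, and reduction/protonation at C11 ends the redox-neutral cascade; the purchased C2/C3 pair selects the chair with O-2 equatorial and O-3 axial (the other chair places O-2 syn-axial to the C4 and C10 methyls), the E-alkene puts C6 equatorial (H-5 α), the axial C4 methyl makes C9 bond equatorially at C10 (trans-decalin, 10β-CH3), and the acceptor arm lies pseudo-equatorial (H-9 α); the closest known reaction types are the NHC-mediated deoxygenative Giese alkylation of tertiary alcohols and the radical cyclisation of epoxypolyenes with trivalent titanium.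

**Step 10**
Reactants: 21 acetonide
Product: 22 S-ethyl (2R,3S,5R,9R,10S)-2,3-dihydroxy-17-oxo-13,14,15,16-tetranorlabd-7-ene-12-thioate
Conditions: TFA/H2O (9:1), CH2Cl2, 0 °C
Reagents that add atoms: none
Why: Acid-catalysed ketal hydrolysis frees the 2α,3α-diol, and the enal and thioester tolerate cold aqueous acid.

**Step 11**
Reactants: 22 diol; 23 angelic acid
Product: 24 S-ethyl (2R,3S,5R,9R,10S)-2,3-bis{[(2Z)-2-methylbut-2-enoyl]oxy}-17-oxo-13,14,15,16-tetranorlabd-7-ene-12-thioate
Conditions: 23 (6 equiv), 2,4,6-trichlorobenzoyl chloride (6 equiv), Et3N (6.5 equiv), toluene, rt, 2 h; then 22, 80 °C, 36 h (no DMAP)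
Reagents that add atoms: angelic acid (23), C/C=C(/C)C(=O)O
Why: Yamaguchi-type mixed-anhydride esterification without a nucleophilic catalyst acylates hindered alcohols with retention at carbon and without isomerising angelate to tiglate.

**Step 12**
Reactants: 25 methyl but-2-ynoate; 26 tributyltin hydride
Product: 27 methyl (2Z)-3-(tributylstannyl)but-2-enoate
Conditions: 26, LDA, THF, 0 °C; PhSCu, −20 °C; then 25, −78 to −48 °C, 4 h; aq NH4Cl
Reagents that add atoms: tributyltin hydride (26), CCCC[SnH](CCCC)CCCC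
Why: Stannylcupration of the ynoate under equilibrating conditions gives the chelation-stabilised adduct, and its protonation places tin cis to the ester (Z).

**Step 13**
Reactants: 24 thioester; 27 stannane
Product: 28 methyl (2R,3S,5R,9R,10S,13Z)-2,3-bis(angeloyloxy)-12,17-dioxolabda-7,13-dien-15-oate (target)
Conditions: 27 (1.5 equiv), Pd2(dba)3 (5 mol%), P(2-furyl)3 (20 mol%), CuO2PPh2 (1.5 equiv), THF/hexanes, 45 °C
Reagents that add atoms: methyl (2Z)-3-(tributylstannyl)but-2-enoate (27), CCCC[Sn](CCCC)(CCCC)/C(C)=C\C(=O)OC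
Why: Liebeskind–Srogl ketone synthesis couples the thioester with the alkenylstannane under neutral conditions with retention of alkene geometry, so the sensitive Z-ene-dicarbonyl unit appears only in the last step and the enal and angelates are untouched.

**Compound list**
1 | (3aR,6aR)-2,2-dimethyldihydrofuro[3,4-d][1,3]dioxol-4(3aH)-one | CC1(C)O[C@@H]2[C@H](O1)COC2=O | starting material
2 | methylmagnesium bromide | C[Mg]Br | starting material
3 | 2-[(4R,5R)-5-(hydroxymethyl)-2,2-dimethyl-1,3-dioxolan-4-yl]propan-2-ol | CC1(C)O[C@@H](C(C)(C)O)[C@H](O1)CO | intermediate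
4 | [(4R,5R)-5-(2-hydroxypropan-2-yl)-2,2-dimethyl-1,3-dioxolan-4-yl]methyl tosylate | CC1(C)O[C@@H](C(C)(C)O)[C@H](O1)COS(=O)(=O)c1ccc(C)cc1 | intermediate
5 | tosylate TES ether | CC1(C)O[C@@H](C(C)(C)O[Si](CC)(CC)CC)[C@H](O1)COS(=O)(=O)c1ccc(C)cc1 | intermediate
6 | lithium acetylide–ethylenediamine complex | [Li+].[C-]#C.NCCN | starting material
7 | homopropargyl dioxolane TES ether | CC1(C)O[C@@H](C(C)(C)O[Si](CC)(CC)CC)[C@H](O1)CC#C | intermediate
8 | trimethylaluminium | C[Al](C)C | starting material
9 | allyl bromide | C=CCBr | starting material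
10 | (E)-alkenyl(dimethyl)alane | CC1(C)O[C@@H](C(C)(C)O[Si](CC)(CC)CC)[C@H](O1)C/C(C)=C/[Al](C)C | intermediate
11 | (E)-1,4-diene TES ether | CC1(C)O[C@@H](C(C)(C)O[Si](CC)(CC)CC)[C@H](O1)C/C(C)=C/CC=C | intermediate
12 | (E)-crotonaldehyde | C/C=C/C=O | starting material
13 | (2E,5E)-dienal TES ether | CC1(C)O[C@@H](C(C)(C)O[Si](CC)(CC)CC)[C@H](O1)C/C(C)=C/C/C=C/C=O | intermediate
14 | (2Z,5E)-2-iododienal TES ether | CC1(C)O[C@@H](C(C)(C)O[Si](CC)(CC)CC)[C@H](O1)C/C(C)=C/C/C=C(\I)C=O | intermediate
15 | (2Z,5E)-2-iododienal carbinol | CC1(C)O[C@@H](C(C)(C)O)[C@H](O1)C/C(C)=C/C/C=C(\I)C=O | intermediate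
16 | acryloyl chloride | C=CC(=O)Cl | starting material
17 | ethanethiol | CCS | starting material
18 | S-ethyl prop-2-enethioate | C=CC(=O)SCC | intermediate
19 | (2E,4E,7E)-4-formyl trienethioate carbinol | CC1(C)O[C@@H](C(C)(C)O)[C@H](O1)C/C(C)=C/C/C=C(\C=C\C(=O)SCC)C=O | intermediate
20 | 2-alkoxy-5,7-di-tert-butyl-3-phenyl-2,3-dihydrobenzoxazole of 19 | CC1(C)O[C@@H](C(C)(C)OC2Oc3c(C(C)(C)C)cc(C(C)(C)C)cc3N2c2ccccc2)[C@H](O1)C/C(C)=C/C/C=C(\C=C\C(=O)SCC)C=O | intermediate
21 | bicyclic acetonide thioester (trans-decalin, 2α,3α-O, H-5α, H-9α, 10β-CH3) | CC1(C)O[C@@H]2[C@H](O1)C[C@]3(C)[C@@H](CC(=O)SCC)C(C=O)=CC[C@H]3C2(C)C | intermediate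
22 | bicyclic 2α,3α-diol thioester | O[C@@H]1[C@H](O)C[C@]2(C)[C@@H](CC(=O)SCC)C(C=O)=CC[C@H]2C1(C)C | intermediate
23 | angelic acid | C/C=C(/C)C(=O)O | starting material
24 | bis-angelate thioester | C/C=C(/C)C(=O)O[C@@H]1[C@H](OC(=O)/C(C)=C\C)C[C@]2(C)[C@@H](CC(=O)SCC)C(C=O)=CC[C@H]2C1(C)C | intermediate
25 | methyl but-2-ynoate | CC#CC(=O)OC | starting material
26 | tributyltin hydride | CCCC[SnH](CCCC)CCCC | starting material
27 | methyl (2Z)-3-(tributylstannyl)but-2-enoate | CCCC[Sn](CCCC)(CCCC)/C(C)=C\C(=O)OC | intermediate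
28 | CNP0141070.1 | C/C=C(/C)C(=O)O[C@@H]1[C@H](OC(=O)/C(C)=C\C)C[C@]2(C)[C@@H](CC(=O)/C(C)=C\C(=O)OC)C(C=O)=CC[C@H]2C1(C)C | target

**Step count and risks**

Total step count: 13. Longest linear sequence: 11 (steps 1–6, 8–11, 13).

Steps most likely to fail:

- **Step 9.** The hindered carbinol may activate slowly, the 6-endo closure is slow, and facial selectivity may be modest. The fallback sets out from 19. Burgess reagent (benzene, 50 °C) dehydrates the carbinol toward a methyl group to give the isopropenyl tetraene F1. Metal-hydride hydrogen-atom transfer (Fe(acac)3, PhSiH3, EtOH, 5 mM, 50 °C) then makes the same C4 radical by delivering H to the 1,1-disubstituted alkene. The reductive 6-endo/6-exo cascade, with its iron enolate protonated by ethanol, comes back to the route at 21.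
- **Step 8.** Sulfur may poison palladium, or the doubly allylic C6H2 may migrate. The fallback sets out from 15. A Heck reaction with sulfur-free acrylic acid (Pd(OAc)2, Ag2CO3, MeCN) gives the trienoic acid F2. Steglich-type thioesterification of F2 with 17 (EDC·HCl, catalytic DMAP, CH2Cl2, 0 °C) comes back to the route at 19.
- **Step 11.** The axial, neopentyl C3–OH may resist acylation, or forcing conditions may give tiglate. The fallback sets out from 19. Aqueous 80% AcOH at 40 °C removes the ketal to give the acyclic triol F3. The mixed anhydride of step 11 acylates its two flexible secondary hydroxyls, leaving the tertiary one free, to give the acyclic bis-angelate F4. The conditions of step 9 then run the bicyclisation through the alkoxybenzoxazoline F5 with the esters already in place, and this comes back to the route at 24.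

**Further compounds**
F1 | step 9 | S-ethyl (2E,4E,7E)-9-[(4R,5S)-2,2-dimethyl-5-(prop-1-en-2-yl)-1,3-dioxolan-4-yl]-4-formyl-8-methylnona-2,4,7-trienethioate | CC1(C)O[C@@H](C(C)=C)[C@H](O1)C/C(C)=C/C/C=C(\C=C\C(=O)SCC)C=O
F2 | step 8 | (2E,4E,7E)-4-formyl-9-[(4R,5R)-5-(2-hydroxypropan-2-yl)-2,2-dimethyl-1,3-dioxolan-4-yl]-8-methylnona-2,4,7-trienoic acid | CC1(C)O[C@@H](C(C)(C)O)[C@H](O1)C/C(C)=C/C/C=C(\C=C\C(=O)O)C=O
F3 | step 11 | S-ethyl (2E,4E,7E,10R,11R)-4-formyl-10,11,12-trihydroxy-8,12-dimethyltrideca-2,4,7-trienethioate | O[C@@H](C(C)(C)O)[C@H](O)C/C(C)=C/C/C=C(\C=C\C(=O)SCC)C=O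
F4 | step 11 | 10,11-bis-angelate of F3 | C/C=C(/C)C(=O)O[C@@H](C(C)(C)O)[C@H](OC(=O)/C(C)=C\C)C/C(C)=C/C/C=C(\C=C\C(=O)SCC)C=O
F5 | step 11 | 2-alkoxy-5,7-di-tert-butyl-3-phenyl-2,3-dihydrobenzoxazole of F4 | C/C=C(/C)C(=O)O[C@@H](C(C)(C)OC1Oc2c(C(C)(C)C)cc(C(C)(C)C)cc2N1c1ccccc1)[C@H](OC(=O)/C(C)=C\C)C/C(C)=C/C/C=C(\C=C\C(=O)SCC)C=O
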